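Find the rival first. Your earlier runs differ in first nucleophile, and what you want is the target.

| flask | starting material | first nucleophile | second nucleophile | protic impurity | remark | time |
|---|---|---|---|---|---|---|
| green | 0.050 M | 0.10 M | 0.055 M | 2.5 mM | run made earlier |  |
| grey | 0.050 M | 0.067 M | 0.055 M | 2.5 mM | run made earlier |  |
| amber | 0.050 M | 0.15 M | 0.055 M | 2.5 mM | run made earlier |  |
| cedar | 0.050 M (fed, over 40 min) | 0.100 M | 0.0550 M | 2.50 mM | all else is in the flask from the start; the feed brings no volume worth counting | 3.0 h |
| ash | 0.050 M | 0.100 M | 0.0550 M (fed, over 40 min) | 2.50 mM | all else is in the flask from the start; the feed brings no volume worth counting | 3.0 h |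
| elm | 0.050 M | 0.100 M | 0.0550 M | 2.50 mM | everything together at the start | 3.0 h |

- green (time / h: target / %, starting material / %): 0.250: 31.5, 47.1; 0.417: 40.5, 27.8; 0.667: 47.6, 12.0; 1.00: 51.8, 4.0; 2.00: 53.6, 0.6; 3.00: 54.6, 0.2
- grey (time / h: target / %, starting material / %): 0.667: 41.3, 12.4; 1.33: 45.9, 1.1; 2.00: 45.6, 0.5; 2.50: 46.0, 0.4; 3.00: 46.3, 0.5; 4.00: 46.1, 0
- amber (time / h: target / %, starting material / %): 0.667: 54.3, 12.0; 1.33: 60.2, 1.3; 2.00: 61.4, 0.6; 2.50: 61.2, 0.5; 3.00: 62.2, 0; 4.00: 61.1, 0.5

(readings scatter by 0.3 percentage points)

* the flask that comes out highest in amount of target, in percent of the starting material charged, or "all alike" when all lie within 1.5 percentage points (cedar / ash / elm / all alike)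
* target at the end, in percent of the starting material charged, cedar
* target at the end, in percent of the starting material charged, ash
* target at the end, in percent of the starting material charged, elm

- a reading or a percentage of target counts all its forms, free or not

Begin with the loss ratio: what is charged but is not target, per unit of target, at the last reading. Grey gives 1.17 and amber gives 0.637. If a rival competes with the first nucleophile, this ratio is a floor plus a slope over c(first nucleophile). These two runs give a slope of 0.0645 M and a floor of 0.207, to be read with their scatter. The second nucleophile, charged at 0.055 M, is my candidate for the rival. Slope over charge is then the capture factor 1.17, a selectivity factor: how strongly the second nucleophile competes at equal concentration. The rival ratio, rival's product per target, is this factor times c(second nucleophile) over c(first nucleophile).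

Starting material reads 12.0% in green and 12.0% in amber after 0.667 h, with first nucleophile at 0.10 M and 0.15 M, so I read its loss as a slow first step (the rate-limiting step) that does not wait for the first nucleophile, with k = 3.18 h⁻¹. In ash the second nucleophile rises linearly during the feed. Weight the fraction fed by the decay of starting material and integrate, and the average molecule sees (1 − exp(−k·t))/(k·t) of the charge, with t the feed time. That is 0.415.

My reckoning: elm and cedar hold their charge of second nucleophile from the start, so I give them a rival ratio of 0.645 and target 54.0%; green, which the two-run reckoning did not use, read 54.6%. Ash has a ratio of 0.268 and target 67.8%.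

The forecast also named ash, but its 59% for ash stands lower than my figure; it gave cedar 53.5% and elm 54.4%, saying “so ash should gain modestly”.

The flasks gave cedar 54.1%, ash 66.9%, elm 54.1%.

    starting material → intermediate (k = 0.0480 min⁻¹)
    first nucleophile + intermediate → target (k = 160 M⁻¹ min⁻¹)
    second nucleophile + intermediate → other capture product (k = 160 M⁻¹ min⁻¹)
    crystals ⇌ target, rate k4*(cs4 - [target]) while solid is left; crystals form when [target] > cs4 (solubility = 21.0 mM, k = 6.40 min⁻¹)
    starting material + target → side product (k = 0.270 M⁻¹ min⁻¹)
    second nucleophile + protic impurity → quenched reagent (k = 32.0 M⁻¹ min⁻¹)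

The gap between ash and cedar is 13 percentage points, and with capture by the second nucleophile removed it is 0.044 points, the largest single effect. At the end ash holds 0.252 of other capture product per target, against my rival ratio of 0.268. Take the factor 1.17 to the neighbour of cedar charged with 0.22 M of second nucleophile: its rival ratio is 2.58, which reckons target at 26.4%, and that flask holds 26.6%.

(The runs were computed with constants of no real substance, and the scatter is random.)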